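Assumption: the target has no stereocentre or stereogenic axis (it is achiral), so there is no enantiomer to control; 3-methyl-4-nitroaniline and diethyl oxalate are taken as the commercial starting materials.

**Retrosynthetic overview**
- Target ⇐ C2 bromination of 4,5,6-tribromo-3-(methylsulfanyl)indole ⇐ C3 sulfenylation of 4,5,6-tribromoindole.
- 4,5,6-Tribromoindole ⇐ saponification and decarboxylation of ethyl 4,5,6-tribromoindole-2-carboxylate.
- The pyrrole ring is the only ring formed (the benzene ring is bought); it is closed by reductive cyclisation of an o-nitroarylpyruvate (Reissert indole synthesis).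
- Key C–C bond (future C3–C2): intermolecular Claisen condensation of 2,3,4-tribromo-6-nitrotoluene with diethyl oxalate.
- 2,3,4-Tribromo-6-nitrotoluene ⇐ Sandmeyer ⇐ 2,6-dibromo-3-methyl-4-nitroaniline ⇐ dibromination of 3-methyl-4-nitroaniline, which fixes the 4,5,6-tribromo pattern before the ring is built.

**Route**

Step 1
Reactants: 1 3-methyl-4-nitroaniline
Product: 2 2,6-dibromo-3-methyl-4-nitroaniline
Conditions: Br2 (2.2 equiv), AcOH, 20 → 50 °C
Reagents that add atoms: bromine, BrBr
Why: Electrophilic aromatic bromination goes to the two positions ortho to NH2 because the para position carries the nitro group and the remaining ring CH is meta to NH2 and ortho to NO2.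

Step 2
Reactants: 2 2,6-dibromo-3-methyl-4-nitroaniline
Product: 4 1,2,3-tribromo-4-methyl-5-nitrobenzene (2,3,4-tribromo-6-nitrotoluene), via diazonium hydrogensulfate 3 (not isolated)
Conditions: NaNO2, conc. H2SO4, AcOH, 0–15 °C; then CuBr (0.3 equiv), 48% aq HBr, 0 → 70 °C
Reagents that add atoms: hydrobromic acid, Br
Why: Nitrosylsulfuric acid diazotises the weakly basic, hindered aniline and the Sandmeyer reaction in bromide medium replaces N2 by Br, so any halide exchange at the activated ortho positions is degenerate.

Step 3
Reactants: 4 1,2,3-tribromo-4-methyl-5-nitrobenzene; 5 diethyl oxalate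
Product: 7 ethyl 3-(2,3,4-tribromo-6-nitrophenyl)-2-oxopropanoate, via potassium enolate 6 (not isolated)
Conditions: KOEt (1.2 equiv), Et2O/EtOH, N2, 0 °C → rt, 20 h; then AcOH/H2O
Reagents that add atoms: none
Why: The methyl group ortho to NO2 is deprotonated by ethoxide and the carbanion acylates non-enolisable diethyl oxalate in a crossed Claisen condensation (first stage of the Reissert indole synthesis), driven by precipitation of the stabilised enolate salt; no stereocentre is formed.

Step 4
Reactants: 7 ethyl 3-(2,3,4-tribromo-6-nitrophenyl)-2-oxopropanoate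
Product: 9 ethyl 4,5,6-tribromo-1H-indole-2-carboxylate, via amino keto ester 8 (not isolated)
Conditions: Fe powder (5 equiv), AcOH/EtOH 1:1, 85 °C, 2 h
Reagents that add atoms: none
Why: Iron in acetic acid reduces the nitro group without touching aryl bromides, and the aniline condenses at once with the adjacent ketone and dehydrates to the aromatic indole (Reissert reductive cyclisation).

Step 5
Reactants: 9 ethyl 4,5,6-tribromo-1H-indole-2-carboxylate
Product: 11 4,5,6-tribromo-1H-indole-2-carboxylic acid, via sodium carboxylate 10 (not isolated)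
Conditions: NaOH (3 equiv), EtOH/THF/H2O, 60 °C; then 2 M HCl to pH 2
Reagents that add atoms: sodium hydroxide, [Na+].[OH-]
Why: Plain ester saponification, to which the aryl bromides and the indole NH are inert.

Step 6
Reactants: 11 4,5,6-tribromo-1H-indole-2-carboxylic acid
Product: 12 4,5,6-tribromo-1H-indole
Conditions: Cu powder (0.2 equiv), quinoline, N2, 200 °C, 1 h
Reagents that add atoms: none
Why: Copper-catalysed thermal protodecarboxylation of indole-2-carboxylic acids is the standard end of the Reissert sequence and is well precedented for bromoindole-2-carboxylic acids when the heating time is kept short.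

Step 7
Reactants: 12 4,5,6-tribromo-1H-indole
Product: 13 4,5,6-tribromo-3-(methylsulfanyl)-1H-indole
Conditions: MeSSMe (0.55 equiv), SO2Cl2 (0.55 equiv), CH2Cl2, −20 → 0 °C; then add to 12 in DMF, 0 °C → rt
Reagents that add atoms: dimethyl disulfide, CSSC (cleaved in the flask by sulfuryl chloride to methanesulfenyl chloride, CSCl, which transfers SMe)
Why: Electrophilic sulfenylation by the sulfenyl chloride takes place at C3, the most nucleophilic indole position, and one equivalent of this strong electrophile is enough even for the deactivated tribromoindole.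

Step 8
Reactants: 13 4,5,6-tribromo-3-(methylsulfanyl)-1H-indole
Product: 14 2,4,5,6-tetrabromo-3-(methylsulfanyl)-1H-indole
Conditions: NBS (1.02 equiv), anhydrous CH2Cl2, dark, −20 → 0 °C
Reagents that add atoms: N-bromosuccinimide, O=C1CCC(=O)N1Br
Why: Electrophilic bromination goes to C2, the only free position of the pyrrole ring and activated by N and the 3-SMe group, while the remaining C7–H sits on the deactivated tribromobenzene ring; dry conditions avoid sulfoxide formation.

**Compound list**
1 | 3-methyl-4-nitroaniline | Cc1cc(N)ccc1[N+](=O)[O-] | starting material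
2 | 2,6-dibromo-3-methyl-4-nitroaniline | Cc1c(Br)c(N)c(Br)cc1[N+](=O)[O-] | intermediate
3 | 2,6-dibromo-3-methyl-4-nitrobenzenediazonium hydrogensulfate | Cc1c(Br)c([N+]#N)c(Br)cc1[N+](=O)[O-].OS(=O)(=O)[O-] | intermediate (not isolated)
4 | 1,2,3-tribromo-4-methyl-5-nitrobenzene (2,3,4-tribromo-6-nitrotoluene) | Cc1c(Br)c(Br)c(Br)cc1[N+](=O)[O-] | intermediate
5 | diethyl oxalate | CCOC(=O)C(=O)OCC | starting material
6 | potassium (Z)-1-ethoxy-1-oxo-3-(2,3,4-tribromo-6-nitrophenyl)prop-2-en-2-olate (geometry drawn as Z, of no consequence) | CCOC(=O)/C([O-])=C/c1c(Br)c(Br)c(Br)cc1[N+](=O)[O-].[K+] | intermediate (not isolated)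
7 | ethyl 3-(2,3,4-tribromo-6-nitrophenyl)-2-oxopropanoate | CCOC(=O)C(=O)Cc1c(Br)c(Br)c(Br)cc1[N+](=O)[O-] | intermediate
8 | ethyl 3-(2-amino-4,5,6-tribromophenyl)-2-oxopropanoate | CCOC(=O)C(=O)Cc1c(Br)c(Br)c(Br)cc1N | intermediate (not isolated)
9 | ethyl 4,5,6-tribromo-1H-indole-2-carboxylate | CCOC(=O)c1cc2c(Br)c(Br)c(Br)cc2[nH]1 | intermediate
10 | sodium 4,5,6-tribromo-1H-indole-2-carboxylate | [Na+].[O-]C(=O)c1cc2c(Br)c(Br)c(Br)cc2[nH]1 | intermediate (not isolated)
11 | 4,5,6-tribromo-1H-indole-2-carboxylic acid | OC(=O)c1cc2c(Br)c(Br)c(Br)cc2[nH]1 | intermediate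
12 | 4,5,6-tribromo-1H-indole | Brc1cc2[nH]ccc2c(Br)c1Br | intermediate
13 | 4,5,6-tribromo-3-(methylsulfanyl)-1H-indole | CSc1c[nH]c2cc(Br)c(Br)c(Br)c12 | intermediate
14 | 2,4,5,6-tetrabromo-3-(methylsulfanyl)-1H-indole | CSc1c(Br)[nH]c2cc(Br)c(Br)c(Br)c12 | target

**Totals**
Total step count: 8. Longest linear sequence: 8 steps (1 → 14).

**Three steps most likely to fail, each with a fallback**

Step 3, the Claisen condensation. The methyl group is flanked by NO2 and Br, and ethoxide could attack the bromine para to the nitro group. The fallback sets out from 4 and avoids alkoxide base: heating 4 with N,N-dimethylformamide dimethyl acetal in DMF at 110–120 °C gives the enamine (E)-N,N-dimethyl-2-(2,3,4-tribromo-6-nitrophenyl)ethen-1-amine F1. Reduction of this with Fe/AcOH at 80 °C closes the ring with loss of dimethylamine (Leimgruber–Batcho indole synthesis). The fallback comes back to the route at 12, bypassing steps 3–6.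

Step 6, the decarboxylation. At 200 °C with copper the tribromoarene may suffer partial debromination or tarring. The fallback sets out from 11 and avoids protodecarboxylation. C3 sulfenylation of 11 with methanesulfenyl chloride, as in step 7, gives 4,5,6-tribromo-3-(methylsulfanyl)-1H-indole-2-carboxylic acid F2. Decarboxylative ipso-bromination of this electron-rich heteroaryl acid (NBS in DMF, or Bu4NBr3/K3PO4 in MeCN at 60–80 °C) replaces CO2H by Br. The fallback comes back to the route directly at 14.

Step 8, the C2 bromination. NBS may oxidise or brominate at sulfur, or over-brominate. The fallback sets out from 13 and replaces electrophilic substitution by directed metalation. Boc2O with catalytic DMAP in MeCN gives tert-butyl 4,5,6-tribromo-3-(methylsulfanyl)-1H-indole-1-carboxylate F3. LDA in THF at −78 °C deprotonates C2 selectively (no halogen–metal exchange with an amide base) to give tert-butyl 4,5,6-tribromo-2-lithio-3-(methylsulfanyl)-1H-indole-1-carboxylate F4. Quenching with 1,2-dibromotetrachloroethane gives tert-butyl 2,4,5,6-tetrabromo-3-(methylsulfanyl)-1H-indole-1-carboxylate F5. TFA in CH2Cl2 at 0 °C removes the Boc group, and the fallback comes back to the route at 14.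

**Further compounds**
F1 | step 3 | (E)-N,N-dimethyl-2-(2,3,4-tribromo-6-nitrophenyl)ethen-1-amine | CN(C)/C=C/c1c(Br)c(Br)c(Br)cc1[N+](=O)[O-]
F2 | step 6 | 4,5,6-tribromo-3-(methylsulfanyl)-1H-indole-2-carboxylic acid | CSc1c(C(=O)O)[nH]c2cc(Br)c(Br)c(Br)c12
F3 | step 8 | tert-butyl 4,5,6-tribromo-3-(methylsulfanyl)-1H-indole-1-carboxylate | CSc1cn(C(=O)OC(C)(C)C)c2cc(Br)c(Br)c(Br)c12
F4 | step 8 | tert-butyl 4,5,6-tribromo-2-lithio-3-(methylsulfanyl)-1H-indole-1-carboxylate | CSc1c([Li])n(C(=O)OC(C)(C)C)c2cc(Br)c(Br)c(Br)c12
F5 | step 8 | tert-butyl 2,4,5,6-tetrabromo-3-(methylsulfanyl)-1H-indole-1-carboxylate | CSc1c(Br)n(C(=O)OC(C)(C)C)c2cc(Br)c(Br)c(Br)c12
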